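## Structural features

The target is a linear B-type procyanidin trimer, epicatechin-(4β→6)-epicatechin-(4β→6)-epicatechin. Each of its three flavan-3-ol units is a chroman (phloroglucinol-type ring A fused to pyran ring C) with a catechol ring B on C2. Two C(sp3)–C(sp2) bonds join the units: C4 of the upper unit to C6 of the middle ring A, and C4 of the middle unit to C6 of the lower ring A. There are eight stereocentres: the contiguous C2/C3/C4 triads of the upper and middle units (2R,3R; 2,3-cis; 3,4-trans; C4 aryl β) and C2/C3 (2R,3R) of the lower unit. The twelve phenols are oxidation-prone, C2 epimerises in base through ring opening of a free phenolate, and the doubly benzylic interflavan bonds are cleaved by strong acid; global benzyl protection with one neutral hydrogenolysis at the end is therefore planned. The real difficulty is twofold: cationic coupling of a C4 electrophile with ring A prefers C8 over C6, and C3 and C4 of the middle unit must be set between two bulky, di-ortho-oxygenated aryl groups. The key step uses the fact that C4 of the middle unit is a diarylmethine ortho to the ring A oxygen that becomes O1. It can be unmasked as an ortho-quinone methide of middle ring A carrying lower ring A on the methide carbon, and a two-carbon aldehyde enamine then supplies C3 and C2.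

## Logic of the disconnections

25 ⇒ 24. The fifteen O–benzyl bonds are cut and a C8–Br bond on the lower ring A is restored. This hides every phenol and alcohol and blocks the one nucleophilic ring A carbon that must stay unsubstituted. The forward step has to remove both kinds of group in one neutral hydrogenolysis.

24 ⇒ 23. O1–C2 of the middle ring C is cut. The ring opens to a phenol and an open-chain benzylic carbinol whose configuration can be set by acyclic control. The forward step must be an SN2 closure with clean inversion, so 23 must be the 2,3-anti (2S,3R) carbinol.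

23 ⇒ 22 ⇒ 21. No skeletal bond is cut; C2 is taken through the ketone. Aryl addition to an α-benzyloxy aldehyde should favour the 2,3-syn carbinol, which would close to the unwanted 2,3-trans ring. The forward steps need an oxidant that spares a free phenol and a chelation-controlled hydride delivery.

21 ⇒ 17 + 18. The C2–ring B bond is cut. Ring B becomes a simple aryl Grignard reagent (19, made from 18), and the middle unit shrinks to a lactol with C2 at the aldehyde oxidation level. The forward step requires only that the lactol opens (20) and accepts the aryl group; the configuration of C2 is not yet needed.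

17 ⇒ 12 + 13. C3–C4 and O1–C2 of the middle ring C are cut. C4 is a diarylmethine ortho to the phenol oxygen, which is the retron of an ortho-quinone methide annulation. One ring and two stereocentres disappear, leaving a benzhydrol and a two-carbon aldehyde. The forward step (through 14, 15 and 16) must control both the enamine face and the methide face at a crowded carbon.

12 ⇒ 7 + 10. The bond between the carbinol carbon and the middle ring A (the future C4–C4a bond) is cut. The phenol of 7 is para to the upper unit and has two equivalent ortho carbons, so the 4→6 pattern of the upper linkage follows from symmetry. The cut gives two flavan-sized halves of similar size. The forward step (through 11) must be strictly ortho-selective with a hindered, electron-rich aldehyde and must stop at the carbinol.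

7 ⇒ 6 ⇒ 3 + 5. The upper C4–aryl bond and one O–Si bond are cut. A C4 electrophile is expected to be attacked anti to the C3 oxygen, which gives the 3,4-trans bond, and the upper unit goes back to a pool-derived flavan. The arene must react through the carbon para to the oxygen that is to be free later; the bulky silyl ether in 5 is there to ensure that.

10 ⇒ 8 ⇒ 2. The C6–CHO bond and the C8–Br bond are cut. Bromination should pick C8, leaving only C6 for formylation (through 9). The forward steps need that regioselectivity and tolerance of benzyl ethers.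

3 ⇒ 2 ⇒ 1 and 5 ⇒ 4. The C4–O bond, the five benzyl ethers and the silyl ether are cut. Compound 2 serves both branches, so the upper and lower units bring their C2 and C3 centres from the chiral pool.

## Other disconnections considered

Alternative 1: The cut removes C4–C4a in both the upper and the middle unit and leads back to the acyclic bis(trans-epoxide) A2, in which each ring A is still a 3,5-dioxygenated aryl ether on C2. In the forward step a Lewis acid would open each epoxide at its benzylic carbon C4, and the ortho carbon of the ether-linked arene would close ring C, giving diol A1.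
- In its favour: two rings are closed in one operation. If the opening stays SN2-like, the trans-epoxide geometry is translated stereospecifically into the 3,4-trans relationship; this is a firmer source of C4 configuration than face selection on a planar methide, and here the alternative is the better. The arene closing the middle ring has two equivalent ortho carbons, so the 4→6 pattern is fixed by symmetry exactly as in the chosen plan (equal). A1 needs only hydrogenolysis, one step after the key step against five (better).
- Against it here: each epoxide carbon C4 carries a 2,4,6-trioxygenated aryl group. Full ionisation at C4, with loss of stereospecificity, and 1,2-hydride shift (Meinwald rearrangement) are expected to compete strongly under the Lewis acid. The two C2 aryl ether centres are benzylic and exposed to the same acid. A2 holds six stereocentres that would have to be built from achiral chalcone-type material; only the lower unit would come from the pool.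
- Comparison: both plans pass through electron-poor benzylic C4, but the chosen plan does so under a weak carboxylic acid. The route to A2 is estimated to be much longer than the nine steps to 12, so the saving after the key step would be more than lost before it.

Alternative 2: The cut removes C4a–C5, C8–C8a and C5–C6 of the middle ring A. It leads to cyclobutenone A4 (upper unit on its sp3 carbon) and siloxyalkyne A5 (lower unit plus the acyclic C2–C4 chain of the middle unit). The forward step is a thermal Danheiser benzannulation: electrocyclic opening of A4, (2+2) addition to A5, a second ring opening, 6π closure and tautomerisation to phenol A3.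
- In its favour: the substitution pattern of the hexasubstituted ring A is dictated by the mechanism and needs neither a symmetric phenol nor a blocking logic; this is equal to the chosen plan and more general. Neutral, acid-free heating is better for the interflavan bond and the benzyl ethers. The two ring A oxygens emerge differentiated (free C5 hydroxyl, silylated C8a oxygen), which suits the later benzylation and ring closure (equal).
- Against it here: the step creates no stereocentre. C2, C3 and C4 of the middle unit must already be present in A5, so the stereochemical problem that the chosen key step addresses is only moved into the fragment synthesis. A5 would need ynolate chemistry on a base-sensitive, heavily functionalised ester. In A4 the bulky flavanyl group sits on the carbon that must rotate outward and then form C5–C6 next to a fully substituted centre, so dimerisation of the ring-opened intermediate or arrest after the (2+2) stage could compete.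
- Comparison: after A3 about five steps would remain (benzylation, two desilylations, Mitsunobu closure, hydrogenolysis), the same as in the chosen route (equal). The two fragments would cost clearly more steps than 7 and 10.

Alternative 3: The cut removes C4a–C5 and C7–C8 of the lower ring A. It leads to malonate A7 (complete upper and middle units with the malonate on C4 of the middle unit) and dimethyl 3-oxoglutarate A8. In the forward step an alkoxide base would drive a double Claisen condensation of the dianion of A8 with both ester groups of A7, and the ring would aromatise to A6.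
- In its favour: ring A grows from a carbon already bonded to C4, so the attachment position of the lower unit cannot be wrong and no C8 blocking group is needed; on regiochemistry the alternative is the better. The reagents are cheap, and the ester on the future C8 could later leave by decarboxylation.
- Against it here: A7 is an α-substituted malonate; deprotonation at the malonate carbon would make both acyl carbons poor electrophiles, and the flavan shields them further. A6 is far from the target: ring C and ring B of the lower unit, with C2 and C3, would still have to be built (estimated eight to ten steps), whereas the chosen plan brings the lower unit in intact from 1. A7 needs the complete middle unit, so C3 and C4 are again left to earlier chemistry.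
- Comparison: the mechanism is classical and robust in simple cases (equal in reliability of bond type), but it forms only achiral arene bonds, and the step count is clearly worse.

Key step: step 9

Remark (availability): 3,5-bis(benzyloxy)phenol (4), 4-bromo-1,2-bis(benzyloxy)benzene (18) and (S)-α,α-diphenylprolinol trimethylsilyl ether are taken as commercial.
Remark (structure check): every centre of 12 and 17 was compared with the target; the upper and middle units are 2R,3R with the C4 aryl trans to the C3 oxygen, the lower unit is 2R,3R, and no descriptor needed correction.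
Remark (design change): capping with free phloroglucinol would leave the para hydroxyl as the most reactive one in a later benzylation, so the para-free phenol 7 is made instead from arene 5, whose silyl ether marks that oxygen and steers the C4 arylation.
Remark (design change): the carbinol oxidation is run with MnO2 because a free, electron-rich phenol is present at that stage.

## Route

Step 1
Reactants: 1 (−)-epicatechin
Product: 2 3,5,7,3',4'-penta-O-benzyl-(−)-epicatechin (2R,3R)
Conditions: BnBr (6 equiv), NaH (6 equiv), DMF, −20 °C → rt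
Reagents that add atoms: benzyl bromide, BrCc1ccccc1
Why: Williamson etherification of the four phenols and the C3 alkoxide; low temperature with the halide present from the start should outpace base-induced C2 epimerisation and C-benzylation, and no stereocentre is touched.

Step 2
Reactants: 2 3,5,7,3',4'-penta-O-benzyl-(−)-epicatechin
Product: 3 4β-(2-ethoxyethoxy)-3,5,7,3',4'-penta-O-benzylepicatechin (2,3-cis; 3,4-trans)
Conditions: DDQ (2 equiv), 2-ethoxyethanol (4 equiv), CH2Cl2, rt
Reagents that add atoms: 2-ethoxyethanol, CCOCCO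
Why: Benzylic oxidation by hydride abstraction at C4, which the 5,7-dioxygenated ring A activates far more than any benzyl ether CH2, followed by trapping with the alcohol anti to the C3 benzyloxy group; the C4 centre is re-formed in step 4 in any case.

Step 3
Reactants: 4 3,5-bis(benzyloxy)phenol
Product: 5 [3,5-bis(benzyloxy)phenoxy]triisopropylsilane
Conditions: iPr3SiCl, imidazole, DMF, rt
Reagents that add atoms: chlorotriisopropylsilane, CC(C)[Si](Cl)(C(C)C)C(C)C
Why: Standard silylation of a phenol; the bulky silyl ether shields both of its ortho carbons in step 4 and marks the oxygen that must be free in step 8.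

Step 4
Reactants: 3 4β-(2-ethoxyethoxy)-3,5,7,3',4'-penta-O-benzylepicatechin; 5 [3,5-bis(benzyloxy)phenoxy]triisopropylsilane
Product: 6 4β-[2,6-bis(benzyloxy)-4-(triisopropylsilyloxy)phenyl]-3,5,7,3',4'-penta-O-benzylepicatechin (3,4-trans)
Conditions: 5 (3 equiv), Me3SiOTf (0.1 equiv), CH2Cl2, −78 → −40 °C
Reagents that add atoms: none
Why: Friedel–Crafts alkylation: the silyl triflate ionises the C4 acetal and arene 5 should attack through the carbon para to the silyloxy group, the only ring position not flanked by the triisopropylsilyl ether. Attack anti to the C3 benzyloxy group should give the 4β (3,4-trans) bond, and excess 5 suppresses self-condensation of 3.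

Step 5
Reactants: 6 4β-[2,6-bis(benzyloxy)-4-(triisopropylsilyloxy)phenyl]-3,5,7,3',4'-penta-O-benzylepicatechin
Product: 7 4β-[2,6-bis(benzyloxy)-4-hydroxyphenyl]-3,5,7,3',4'-penta-O-benzylepicatechin (upper unit carrying the future middle ring A as a para-free phenol)
Conditions: Bu4NF, AcOH, THF, 0 °C
Reagents that add atoms: none
Why: Fluoride cleavage of an aryl silyl ether, buffered so that no free phenoxide accumulates; benzyl ethers are inert, and the freed hydroxyl is para to the flavan so that its two ortho carbons are equivalent.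

Step 6
Reactants: 2 3,5,7,3',4'-penta-O-benzyl-(−)-epicatechin
Product: 8 8-bromo-3,5,7,3',4'-penta-O-benzylepicatechin
Conditions: NBS (1.0 equiv), CH2Cl2, −78 °C → rt
Reagents that add atoms: N-bromosuccinimide, O=C1CCC(=O)N1Br
Why: Electrophilic aromatic bromination; ring A is the most electron-rich arene, and C8 (between O1 and the C7 ether) should react in preference to C6, which lies between two benzyloxy groups. The bromine blocks C8 until step 14.

Step 7
Reactants: 8 8-bromo-3,5,7,3',4'-penta-O-benzylepicatechin
Product: 10 8-bromo-6-formyl-3,5,7,3',4'-penta-O-benzylepicatechin, via Vilsmeier iminium salt 9 (not isolated)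
Conditions: POCl3, DMF, 0 → 60 °C; then H2O, rt
Reagents that add atoms: N,N-dimethylformamide, CN(C)C=O (formyl carbon); water, O (carbonyl oxygen on hydrolysis of 9)
Why: Vilsmeier–Haack formylation at C6, the only free position of the trialkoxy ring A; the iminium salt is hydrolysed on work-up and the benzyl ethers tolerate the conditions.

Step 8
Reactants: 7 4β-[2,6-bis(benzyloxy)-4-hydroxyphenyl]-3,5,7,3',4'-penta-O-benzylepicatechin; 10 8-bromo-6-formyl-3,5,7,3',4'-penta-O-benzylepicatechin
Product: 12 ortho-hydroxybenzhydrol: 7 in which the ring carbon ortho to the free hydroxyl bears a CH(OH) group bonded to C6 of 8-bromo-3,5,7,3',4'-penta-O-benzylepicatechin (both carbinol epimers), via bromomagnesium phenoxide 11 (not isolated)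
Conditions: EtMgBr (1.0 equiv), Et2O, 0 °C; solvent change to toluene; 10 (1.1 equiv), rt; pH 7 buffer
Reagents that add atoms: none
Why: Magnesium-phenoxide-directed ortho-hydroxyalkylation: in a non-donor solvent the aldehyde binds to the phenoxide magnesium and is attacked by the ortho carbon through a six-membered transition state. Both ortho carbons are equivalent, which fixes the 4→6 pattern of the upper linkage, and the carbinol centre need not be controlled because step 9 planarises it.

Step 9
Reactants: 12 ortho-hydroxybenzhydrol (both carbinol epimers); 13 benzyloxyacetaldehyde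
Product: 17 middle-unit lactol (2-hydroxychroman; 3R benzyloxy; 3,4-trans; anomer mixture), via enamine 14 (not isolated), via ortho-quinone methide 15 (not isolated), via aminal 16 (not isolated)
Conditions: 13 (3 equiv), (S)-α,α-diphenylprolinol trimethylsilyl ether (20 mol %), PhCO2H (20 mol %), CH2Cl2, 0 °C → rt
Reagents that add atoms: water, O (formed in the flask when 14 and 15 arise; no external reagent)
Why: Benzoic acid assists loss of water from either carbinol epimer of 12 to one planar ortho-quinone methide 15, while 13 condenses with the amine to the E-enamine 14. The nucleophilic enamine carbon adds to the methide carbon (C4), forming C3–C4 and restoring the middle ring A as a phenoxide, whose oxygen then adds to the iminium carbon to give the N,O-aminal 16; hydrolysis releases 17 and the catalyst. The closest known reaction type is the chiral secondary-amine-catalysed formal oxa-(4+2) annulation of aldehydes with ortho-quinone methides generated in situ from ortho-hydroxybenzhydrols; only the α-benzyloxy aldehyde and the two di-ortho-substituted aryl groups at the methide are new. Ring C of the middle unit closes in the second event by 6-exo-trig attack of the phenoxide oxygen on the iminium carbon (O1–C2), after the intermolecular C3–C4 bond has formed. C3 is controlled by the catalyst: the diphenyl(silyloxy)methyl group of the (S)-amine shields one face of the s-trans E-enamine, and bonding on the open face gives 3R. C4 is controlled by the topology of the same transition state, with the enamine nitrogen over the heterodiene oxygen and the benzyloxy group turned outward, which places the lower aryl group trans to the C3 oxygen; amine-mediated equilibration at the enolisable C3 of the open hydroxy aldehyde should also drain any 3,4-cis adduct to this more stable trans arrangement. The step needs C-attack at the methide in preference to aldehyde self-aldol and a single site of annulation: the only free phenol of 12 is ortho to the carbinol, the C8 bromine blocks the lower ring A against arylation by 15, and all other oxygens are benzyl ethers. The anomeric mixture at C2 is of no consequence because C2 is re-formed in steps 10 to 13.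

Step 10
Reactants: 17 middle-unit lactol; 18 4-bromo-1,2-bis(benzyloxy)benzene
Product: 21 phenol carbinol: ring-opened middle unit with free C8a hydroxyl and a C2 secondary alcohol bearing the 3,4-bis(benzyloxy)phenyl group (C2 epimers; 3R; C4 unchanged), via aryl Grignard reagent 19 (not isolated), via ring-opened aldehyde 20 (not isolated)
Conditions: 18, Mg, THF, rt; then 17 added to 19 (4 equiv), THF, 0 °C → rt; pH 7 buffer
Reagents that add atoms: none
Why: Grignard addition to a lactol: the first equivalent deprotonates and opens the lactol to the aldehyde, the second adds to the carbonyl. Chelation should favour the 2,3-syn epimer, but the C2 configuration is not needed because C2 is oxidised in step 11.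

Step 11
Reactants: 21 phenol carbinol (C2 epimers)
Product: 22 phenol ketone: 21 with C2 as the 3,4-bis(benzyloxy)phenyl ketone (3R)
Conditions: MnO2 (activated, excess), CH2Cl2, rt
Reagents that add atoms: none
Why: MnO2 oxidation of an electron-rich benzylic alcohol to the aryl ketone; the heterogeneous oxidant is selective for activated alcohols and should leave the hindered phenol and the benzyl ethers alone, and the neutral medium should not epimerise C3.

Step 12
Reactants: 22 phenol ketone
Product: 23 (2S,3R)-carbinol: 2,3-anti epimer of 21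
Conditions: Zn(BH4)2, Et2O/CH2Cl2, −30 → 0 °C
Reagents that add atoms: none
Why: Chelation-controlled ketone reduction: zinc bridges the carbonyl and the C3 benzyloxy oxygen, and hydride adds from the face opposite the C4 diarylmethyl group, which should give the 2,3-anti (2S,3R) alcohol needed for inversion.

Step 13
Reactants: 23 (2S,3R)-carbinol
Product: 24 pentadeca-O-benzyl-8-bromo-epicatechin-(4β→6)-epicatechin-(4β→6)-epicatechin (bromine on C8 of the lower unit)
Conditions: PPh3, DIAD, THF, 0 °C → rt, high dilution
Reagents that add atoms: none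
Why: Mitsunobu etherification: the phenol displaces the activated C2 oxygen intramolecularly (6-exo-tet) with inversion, turning the 2,3-anti carbinol into the 2,3-cis (2R,3R) pyran ring of the middle unit.

Step 14
Reactants: 24 pentadeca-O-benzyl-8-bromo trimer
Product: 25 epicatechin-(4β→6)-epicatechin-(4β→6)-epicatechin (target)
Conditions: H2 (1 atm), Pd(OH)2/C, Et3N, THF/MeOH/H2O, rt
Reagents that add atoms: none
Why: Hydrogenolysis over Pd(OH)2 on carbon removes the fifteen benzyl ethers and reduces the C8–Br bond, with the amine taking up HBr; no stereocentre is affected and the buffered neutral medium spares the interflavan bonds.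

## Compound list

1 | (−)-epicatechin | O[C@@H]1Cc2c(O)cc(O)cc2O[C@@H]1c1ccc(O)c(O)c1 | starting material
2 | 3,5,7,3',4'-penta-O-benzyl-(−)-epicatechin | c1c(OCc9ccccc9)cc2c(c1OCc9ccccc9)C[C@@H](OCc9ccccc9)[C@@H](c8ccc(OCc9ccccc9)c(OCc9ccccc9)c8)O2 | intermediate
3 | 4β-(2-ethoxyethoxy)-3,5,7,3',4'-penta-O-benzylepicatechin | c9ccccc9COc1cc(OCc9ccccc9)c2c(c1)O[C@H](c8ccc(OCc9ccccc9)c(OCc9ccccc9)c8)[C@H](OCc9ccccc9)[C@H]2OCCOCC | intermediate
4 | 3,5-bis(benzyloxy)phenol | Oc1cc(OCc2ccccc2)cc(OCc2ccccc2)c1 | starting material
5 | [3,5-bis(benzyloxy)phenoxy]triisopropylsilane | CC(C)[Si](Oc1cc(OCc2ccccc2)cc(OCc2ccccc2)c1)(C(C)C)C(C)C | intermediate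
6 | 4β-[2,6-bis(benzyloxy)-4-(triisopropylsilyloxy)phenyl]-3,5,7,3',4'-penta-O-benzylepicatechin | c9ccccc9COc1cc(OCc9ccccc9)c2c(c1)O[C@H](c8ccc(OCc9ccccc9)c(OCc9ccccc9)c8)[C@H](OCc9ccccc9)[C@H]2c3c(OCc9ccccc9)cc(O[Si](C(C)C)(C(C)C)C(C)C)cc3OCc9ccccc9 | intermediate
7 | 4β-[2,6-bis(benzyloxy)-4-hydroxyphenyl]-3,5,7,3',4'-penta-O-benzylepicatechin | c9ccccc9COc1cc(OCc9ccccc9)c2c(c1)O[C@H](c8ccc(OCc9ccccc9)c(OCc9ccccc9)c8)[C@H](OCc9ccccc9)[C@H]2c3c(OCc9ccccc9)cc(O)cc3OCc9ccccc9 | intermediate
8 | 8-bromo-3,5,7,3',4'-penta-O-benzylepicatechin | c1c(OCc9ccccc9)c(Br)c2c(c1OCc9ccccc9)C[C@@H](OCc9ccccc9)[C@@H](c8ccc(OCc9ccccc9)c(OCc9ccccc9)c8)O2 | intermediate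
9 | Vilsmeier iminium salt: C6 N,N-dimethyliminium chloride of 8 | C[N+](C)=Cc1c(OCc9ccccc9)c(Br)c2c(c1OCc9ccccc9)C[C@@H](OCc9ccccc9)[C@@H](c8ccc(OCc9ccccc9)c(OCc9ccccc9)c8)O2.[Cl-] | intermediate
10 | 8-bromo-6-formyl-3,5,7,3',4'-penta-O-benzylepicatechin | O=Cc1c(OCc9ccccc9)c(Br)c2c(c1OCc9ccccc9)C[C@@H](OCc9ccccc9)[C@@H](c8ccc(OCc9ccccc9)c(OCc9ccccc9)c8)O2 | intermediate
11 | bromomagnesium phenoxide of 7 | c9ccccc9COc1cc(OCc9ccccc9)c2c(c1)O[C@H](c8ccc(OCc9ccccc9)c(OCc9ccccc9)c8)[C@H](OCc9ccccc9)[C@H]2c3c(OCc9ccccc9)cc(O[Mg]Br)cc3OCc9ccccc9 | intermediate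
12 | ortho-hydroxybenzhydrol joining 7 and the lower unit (both carbinol epimers) | c9ccccc9COc1cc(OCc9ccccc9)c2c(c1)O[C@H](c8ccc(OCc9ccccc9)c(OCc9ccccc9)c8)[C@H](OCc9ccccc9)[C@H]2c3c(OCc9ccccc9)cc(O)c(c3OCc9ccccc9)C(O)c5c(OCc9ccccc9)c(Br)c6c(c5OCc9ccccc9)C[C@@H](OCc9ccccc9)[C@@H](c8ccc(OCc9ccccc9)c(OCc9ccccc9)c8)O6 | intermediate
13 | benzyloxyacetaldehyde | O=CCOCc1ccccc1 | starting material
14 | E-enamine of 13 with (S)-α,α-diphenylprolinol trimethylsilyl ether | c1ccccc1CO/C=C/N1CCC[C@H]1C(c1ccccc1)(c1ccccc1)O[Si](C)(C)C | intermediate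
15 | ortho-quinone methide of the middle ring A with the lower ring A on the methide carbon | c9ccccc9COc1cc(OCc9ccccc9)c2c(c1)O[C@H](c8ccc(OCc9ccccc9)c(OCc9ccccc9)c8)[C@H](OCc9ccccc9)[C@H]2C3=C(OCc9ccccc9)C(=Cc5c(OCc9ccccc9)c(Br)c6c(c5OCc9ccccc9)C[C@@H](OCc9ccccc9)[C@@H](c8ccc(OCc9ccccc9)c(OCc9ccccc9)c8)O6)C(=O)C=C3OCc9ccccc9 | intermediate
16 | cyclic N,O-aminal: 17 with the catalyst nitrogen on C2 in place of hydroxyl | c9ccccc9COc1cc(OCc9ccccc9)c2c(c1)O[C@H](c8ccc(OCc9ccccc9)c(OCc9ccccc9)c8)[C@H](OCc9ccccc9)[C@H]2c3c(OCc9ccccc9)cc4c(c3OCc9ccccc9)[C@H](c5c(OCc9ccccc9)c(Br)c6c(c5OCc9ccccc9)C[C@@H](OCc9ccccc9)[C@@H](c8ccc(OCc9ccccc9)c(OCc9ccccc9)c8)O6)[C@@H](OCc9ccccc9)C(N7CCC[C@H]7C(c8ccccc8)(c8ccccc8)O[Si](C)(C)C)O4 | intermediate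
17 | middle-unit lactol (3R benzyloxy; 3,4-trans; anomer mixture) | c9ccccc9COc1cc(OCc9ccccc9)c2c(c1)O[C@H](c8ccc(OCc9ccccc9)c(OCc9ccccc9)c8)[C@H](OCc9ccccc9)[C@H]2c3c(OCc9ccccc9)cc4c(c3OCc9ccccc9)[C@H](c5c(OCc9ccccc9)c(Br)c6c(c5OCc9ccccc9)C[C@@H](OCc9ccccc9)[C@@H](c8ccc(OCc9ccccc9)c(OCc9ccccc9)c8)O6)[C@@H](OCc9ccccc9)C(O)O4 | intermediate
18 | 4-bromo-1,2-bis(benzyloxy)benzene | Brc1ccc(OCc2ccccc2)c(OCc2ccccc2)c1 | starting material
19 | 3,4-bis(benzyloxy)phenylmagnesium bromide | Br[Mg]c1ccc(OCc2ccccc2)c(OCc2ccccc2)c1 | intermediate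
20 | ring-opened α-benzyloxy aldehyde as its bromomagnesium phenoxide | c9ccccc9COc1cc(OCc9ccccc9)c2c(c1)O[C@H](c8ccc(OCc9ccccc9)c(OCc9ccccc9)c8)[C@H](OCc9ccccc9)[C@H]2c3c(OCc9ccccc9)cc(O[Mg]Br)c(c3OCc9ccccc9)[C@H](c5c(OCc9ccccc9)c(Br)c6c(c5OCc9ccccc9)C[C@@H](OCc9ccccc9)[C@@H](c8ccc(OCc9ccccc9)c(OCc9ccccc9)c8)O6)[C@@H](OCc9ccccc9)C=O | intermediate
21 | phenol carbinol (C2 epimers) | c9ccccc9COc1cc(OCc9ccccc9)c2c(c1)O[C@H](c8ccc(OCc9ccccc9)c(OCc9ccccc9)c8)[C@H](OCc9ccccc9)[C@H]2c3c(OCc9ccccc9)cc(O)c(c3OCc9ccccc9)[C@H](c5c(OCc9ccccc9)c(Br)c6c(c5OCc9ccccc9)C[C@@H](OCc9ccccc9)[C@@H](c8ccc(OCc9ccccc9)c(OCc9ccccc9)c8)O6)[C@@H](OCc9ccccc9)C(O)c8ccc(OCc9ccccc9)c(OCc9ccccc9)c8 | intermediate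
22 | phenol ketone | c9ccccc9COc1cc(OCc9ccccc9)c2c(c1)O[C@H](c8ccc(OCc9ccccc9)c(OCc9ccccc9)c8)[C@H](OCc9ccccc9)[C@H]2c3c(OCc9ccccc9)cc(O)c(c3OCc9ccccc9)[C@H](c5c(OCc9ccccc9)c(Br)c6c(c5OCc9ccccc9)C[C@@H](OCc9ccccc9)[C@@H](c8ccc(OCc9ccccc9)c(OCc9ccccc9)c8)O6)[C@@H](OCc9ccccc9)C(=O)c8ccc(OCc9ccccc9)c(OCc9ccccc9)c8 | intermediate
23 | (2S,3R)-carbinol (2,3-anti) | c9ccccc9COc1cc(OCc9ccccc9)c2c(c1)O[C@H](c8ccc(OCc9ccccc9)c(OCc9ccccc9)c8)[C@H](OCc9ccccc9)[C@H]2c3c(OCc9ccccc9)cc(O)c(c3OCc9ccccc9)[C@H](c5c(OCc9ccccc9)c(Br)c6c(c5OCc9ccccc9)C[C@@H](OCc9ccccc9)[C@@H](c8ccc(OCc9ccccc9)c(OCc9ccccc9)c8)O6)[C@@H](OCc9ccccc9)[C@@H](O)c8ccc(OCc9ccccc9)c(OCc9ccccc9)c8 | intermediate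
24 | pentadeca-O-benzyl-8-bromo-epicatechin-(4β→6)-epicatechin-(4β→6)-epicatechin | c9ccccc9COc1cc(OCc9ccccc9)c2c(c1)O[C@H](c8ccc(OCc9ccccc9)c(OCc9ccccc9)c8)[C@H](OCc9ccccc9)[C@H]2c3c(OCc9ccccc9)cc4c(c3OCc9ccccc9)[C@H](c5c(OCc9ccccc9)c(Br)c6c(c5OCc9ccccc9)C[C@@H](OCc9ccccc9)[C@@H](c8ccc(OCc9ccccc9)c(OCc9ccccc9)c8)O6)[C@@H](OCc9ccccc9)[C@@H](c8ccc(OCc9ccccc9)c(OCc9ccccc9)c8)O4 | intermediate
25 | epicatechin-(4β→6)-epicatechin-(4β→6)-epicatechin | Oc1cc(O)c2c(c1)O[C@H](c1ccc(O)c(O)c1)[C@H](O)[C@H]2c1c(O)cc2c(c1O)[C@H](c1c(O)cc3c(c1O)C[C@@H](O)[C@@H](c1ccc(O)c(O)c1)O3)[C@@H](O)[C@@H](c1ccc(O)c(O)c1)O2 | target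

## Step count and least certain steps

Total step count: 14. Longest linear sequence: 11 steps from 1 (steps 1, 2, 4, 5, 8, 9, 10, 11, 12, 13, 14); the lower-unit branch (steps 6, 7) and the arene branch (step 3) are convergent.

Step 9 (key step). The most likely failure is slow carbon–carbon bond formation at a methide carbon flanked by two di-ortho-substituted rings. Self-aldol of 13, reversible trapping of the amine by 15, or decomposition of 15 could then take over. The second risk is weak face selection at C4, which the catalyst controls only through the topology of the approach and which cannot be repaired later. The fallback sets out from 12 and replaces the bulky chiral enamine by a small achiral nucleophile. A Mukaiyama–Michael addition of the silyl ketene acetal of methyl benzyloxyacetate F1 to the methide, generated with catalytic Sc(OTf)3 in CH2Cl2 at low temperature, would give the phenol ester F2. On warming with a trace of acid this should lactonise to the dihydrocoumarin F3, whose C3 can be equilibrated to the 3,4-trans arrangement with an amine base. The two C4 epimers are diastereomers because of the resident flavan centres and would be separated. Reduction of F3 with iBu2AlH in CH2Cl2 at −78 °C returns to the route at 17.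

Step 8. The most likely failure is lack of addition, because 10 is a hindered and electronically deactivated 2,4,6-trialkoxybenzaldehyde. Further ionisation of the product carbinol on magnesium with a second arylation is the other risk. The fallback reverses the polarity. Starting from 7, magnesium-mediated ortho-formylation (MgCl2, Et3N, paraformaldehyde, MeCN, reflux) would give the salicylaldehyde F4. Starting from 8, iodination at C6 with N-iodosuccinimide and catalytic CF3CO2H would give the 6-iodo-8-bromo flavan F5. Selective iodine–magnesium exchange with iPrMgCl·LiCl in THF at −40 °C would give the arylmagnesium chloride F6, which is added to F4 (deprotonated beforehand with one equivalent of iPrMgCl). This returns to the route at 12.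

Step 4. The most likely failure is attack of 5 through a carbon ortho to the silyl ether, or double alkylation, giving regioisomeric arylation products. The fallback sets out from 3 and uses a symmetric nucleophile. Friedel–Crafts capping with excess phloroglucinol (Me3SiOTf, THF/CH2Cl2) would give the 4β-(2,4,6-trihydroxyphenyl) flavan F7. Silylation of its least hindered para hydroxyl with iPr3SiCl and imidazole would give F8. Benzylation of the two remaining hindered hydroxyls (BnBr, K2CO3, acetone) returns to the route at 6, at the cost of two extra steps.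

Step 11. The most likely failure is competing oxidation of the free, electron-rich phenol (dehydrogenation through its ortho or para benzylic C–H) instead of, or after, the carbinol oxidation. The fallback sets out from 17 and brings C2 in at the acid oxidation level, so that no oxidation is run beside a free phenol. Oxidation of the lactol with Ag2CO3 on Celite in toluene would give the lactone F3. Ring opening with Me3Al and N,O-dimethylhydroxylamine hydrochloride would give the phenol Weinreb amide F9. Addition of 19 then gives the ketone and returns to the route at 22.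

Step 13. The most likely failure is ionisation of the activated 3,4-dialkoxybenzylic oxygen, so that the closure runs through an open cation and the inversion is lost. The fallback sets out from 22 and forms O1–C2 before the C2 hydrogen is delivered. With Et3SiH and Me3SiOTf in CH2Cl2 at −78 °C, the cyclic hemiketal tautomer F10 of 22 should ionise to the 2-aryl oxocarbenium triflate F11. Silane delivery anti to the C3 benzyloxy group is expected to give the 2,3-cis ring and returns to the route at 24. The face selectivity of this hydride transfer next to the C4 aryl group is the open point of this fallback.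

## Further compounds

F1 | step 9 | silyl ketene acetal of methyl benzyloxyacetate | COC(=COCc1ccccc1)O[Si](C)(C)C
F2 | step 9 | phenol methyl ester (Mukaiyama–Michael adduct; 3R; 3,4-trans after equilibration) | c9ccccc9COc1cc(OCc9ccccc9)c2c(c1)O[C@H](c8ccc(OCc9ccccc9)c(OCc9ccccc9)c8)[C@H](OCc9ccccc9)[C@H]2c3c(OCc9ccccc9)cc(O)c(c3OCc9ccccc9)[C@H](c5c(OCc9ccccc9)c(Br)c6c(c5OCc9ccccc9)C[C@@H](OCc9ccccc9)[C@@H](c8ccc(OCc9ccccc9)c(OCc9ccccc9)c8)O6)[C@@H](OCc9ccccc9)C(=O)OC
F3 | step 9 | middle-unit lactone (3,4-trans dihydrocoumarin) | c9ccccc9COc1cc(OCc9ccccc9)c2c(c1)O[C@H](c8ccc(OCc9ccccc9)c(OCc9ccccc9)c8)[C@H](OCc9ccccc9)[C@H]2c3c(OCc9ccccc9)cc4c(c3OCc9ccccc9)[C@H](c5c(OCc9ccccc9)c(Br)c6c(c5OCc9ccccc9)C[C@@H](OCc9ccccc9)[C@@H](c8ccc(OCc9ccccc9)c(OCc9ccccc9)c8)O6)[C@@H](OCc9ccccc9)C(=O)O4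
F4 | step 8 | salicylaldehyde of 7 (formyl ortho to the free hydroxyl) | c9ccccc9COc1cc(OCc9ccccc9)c2c(c1)O[C@H](c8ccc(OCc9ccccc9)c(OCc9ccccc9)c8)[C@H](OCc9ccccc9)[C@H]2c3c(OCc9ccccc9)cc(O)c(C=O)c3OCc9ccccc9
F5 | step 8 | 8-bromo-6-iodo-3,5,7,3',4'-penta-O-benzylepicatechin | Ic1c(OCc9ccccc9)c(Br)c2c(c1OCc9ccccc9)C[C@@H](OCc9ccccc9)[C@@H](c8ccc(OCc9ccccc9)c(OCc9ccccc9)c8)O2
F6 | step 8 | C6 arylmagnesium chloride of the 8-bromo lower unit | Cl[Mg]c1c(OCc9ccccc9)c(Br)c2c(c1OCc9ccccc9)C[C@@H](OCc9ccccc9)[C@@H](c8ccc(OCc9ccccc9)c(OCc9ccccc9)c8)O2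
F7 | step 4 | 4β-(2,4,6-trihydroxyphenyl)-3,5,7,3',4'-penta-O-benzylepicatechin | c9ccccc9COc1cc(OCc9ccccc9)c2c(c1)O[C@H](c8ccc(OCc9ccccc9)c(OCc9ccccc9)c8)[C@H](OCc9ccccc9)[C@H]2c3c(O)cc(O)cc3O
F8 | step 4 | 4β-[2,6-dihydroxy-4-(triisopropylsilyloxy)phenyl]-3,5,7,3',4'-penta-O-benzylepicatechin | c9ccccc9COc1cc(OCc9ccccc9)c2c(c1)O[C@H](c8ccc(OCc9ccccc9)c(OCc9ccccc9)c8)[C@H](OCc9ccccc9)[C@H]2c3c(O)cc(O[Si](C(C)C)(C(C)C)C(C)C)cc3O
F9 | step 11 | phenol Weinreb amide from ring opening of the lactone | c9ccccc9COc1cc(OCc9ccccc9)c2c(c1)O[C@H](c8ccc(OCc9ccccc9)c(OCc9ccccc9)c8)[C@H](OCc9ccccc9)[C@H]2c3c(OCc9ccccc9)cc(O)c(c3OCc9ccccc9)[C@H](c5c(OCc9ccccc9)c(Br)c6c(c5OCc9ccccc9)C[C@@H](OCc9ccccc9)[C@@H](c8ccc(OCc9ccccc9)c(OCc9ccccc9)c8)O6)[C@@H](OCc9ccccc9)C(=O)N(C)OC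
F10 | step 13 | cyclic hemiketal tautomer of 22 | c9ccccc9COc1cc(OCc9ccccc9)c2c(c1)O[C@H](c8ccc(OCc9ccccc9)c(OCc9ccccc9)c8)[C@H](OCc9ccccc9)[C@H]2c3c(OCc9ccccc9)cc4c(c3OCc9ccccc9)[C@H](c5c(OCc9ccccc9)c(Br)c6c(c5OCc9ccccc9)C[C@@H](OCc9ccccc9)[C@@H](c8ccc(OCc9ccccc9)c(OCc9ccccc9)c8)O6)[C@@H](OCc9ccccc9)C(O)(c8ccc(OCc9ccccc9)c(OCc9ccccc9)c8)O4
F11 | step 13 | 2-aryl oxocarbenium triflate of the middle unit | c9ccccc9COc1cc(OCc9ccccc9)c2c(c1)O[C@H](c8ccc(OCc9ccccc9)c(OCc9ccccc9)c8)[C@H](OCc9ccccc9)[C@H]2c3c(OCc9ccccc9)cc4c(c3OCc9ccccc9)[C@H](c5c(OCc9ccccc9)c(Br)c6c(c5OCc9ccccc9)C[C@@H](OCc9ccccc9)[C@@H](c8ccc(OCc9ccccc9)c(OCc9ccccc9)c8)O6)[C@@H](OCc9ccccc9)C(c8ccc(OCc9ccccc9)c(OCc9ccccc9)c8)=[O+]4.[O-]S(=O)(=O)C(F)(F)F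
A1 | alternative 1 | tridecabenzyl 8-bromo trimer with free C3 hydroxyls on the upper and middle units | c9ccccc9COc1cc(OCc9ccccc9)c2c(c1)O[C@H](c8ccc(OCc9ccccc9)c(OCc9ccccc9)c8)[C@H](O)[C@H]2c3c(OCc9ccccc9)cc4c(c3OCc9ccccc9)[C@H](c5c(OCc9ccccc9)c(Br)c6c(c5OCc9ccccc9)C[C@@H](OCc9ccccc9)[C@@H](c8ccc(OCc9ccccc9)c(OCc9ccccc9)c8)O6)[C@@H](O)[C@@H](c8ccc(OCc9ccccc9)c(OCc9ccccc9)c8)O4
A2 | alternative 1 | acyclic bis(trans-epoxide) with both rings C open | c9ccccc9COc1cc(OCc9ccccc9)cc(c1)O[C@H](c8ccc(OCc9ccccc9)c(OCc9ccccc9)c8)[C@@H]2O[C@H]2c3c(OCc9ccccc9)cc(O[C@H](c8ccc(OCc9ccccc9)c(OCc9ccccc9)c8)[C@@H]4O[C@H]4c5c(OCc9ccccc9)c(Br)c6c(c5OCc9ccccc9)C[C@@H](OCc9ccccc9)[C@@H](c8ccc(OCc9ccccc9)c(OCc9ccccc9)c8)O6)cc3OCc9ccccc9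
A3 | alternative 2 | middle ring A phenol with free C5 hydroxyl, silylated C8a oxygen and open ring C | c9ccccc9COc1cc(OCc9ccccc9)c2c(c1)O[C@H](c8ccc(OCc9ccccc9)c(OCc9ccccc9)c8)[C@H](OCc9ccccc9)[C@H]2c3c(OCc9ccccc9)cc(O[Si](C(C)C)(C(C)C)C(C)C)c(c3O)[C@H](c5c(OCc9ccccc9)c(Br)c6c(c5OCc9ccccc9)C[C@@H](OCc9ccccc9)[C@@H](c8ccc(OCc9ccccc9)c(OCc9ccccc9)c8)O6)[C@@H](OCc9ccccc9)[C@@H](O[Si](C)(C)C(C)(C)C)c8ccc(OCc9ccccc9)c(OCc9ccccc9)c8
A4 | alternative 2 | upper-unit cyclobutenone: 3-benzyloxy-4-(flavan-4β-yl)cyclobut-2-enone | c9ccccc9COc1cc(OCc9ccccc9)c2c(c1)O[C@H](c8ccc(OCc9ccccc9)c(OCc9ccccc9)c8)[C@H](OCc9ccccc9)[C@H]2C3C(=O)C=C3OCc9ccccc9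
A5 | alternative 2 | lower-unit siloxyalkyne carrying the acyclic C2–C4 chain of the middle unit | CC(C)[Si](C(C)C)(C(C)C)OC#C[C@H](c5c(OCc9ccccc9)c(Br)c6c(c5OCc9ccccc9)C[C@@H](OCc9ccccc9)[C@@H](c8ccc(OCc9ccccc9)c(OCc9ccccc9)c8)O6)[C@@H](OCc9ccccc9)[C@@H](O[Si](C)(C)C(C)(C)C)c8ccc(OCc9ccccc9)c(OCc9ccccc9)c8
A6 | alternative 3 | dimer with a dimethyl trihydroxyisophthalate ring on C4 of the middle unit | c9ccccc9COc1cc(OCc9ccccc9)c2c(c1)O[C@H](c8ccc(OCc9ccccc9)c(OCc9ccccc9)c8)[C@H](OCc9ccccc9)[C@H]2c3c(OCc9ccccc9)cc4c(c3OCc9ccccc9)[C@H](c5c(O)c(C(=O)OC)c(O)c(C(=O)OC)c5O)[C@@H](OCc9ccccc9)[C@@H](c8ccc(OCc9ccccc9)c(OCc9ccccc9)c8)O4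
A7 | alternative 3 | dimer with a dimethyl malonate on C4 of the middle unit | c9ccccc9COc1cc(OCc9ccccc9)c2c(c1)O[C@H](c8ccc(OCc9ccccc9)c(OCc9ccccc9)c8)[C@H](OCc9ccccc9)[C@H]2c3c(OCc9ccccc9)cc4c(c3OCc9ccccc9)[C@H](C(C(=O)OC)C(=O)OC)[C@@H](OCc9ccccc9)[C@@H](c8ccc(OCc9ccccc9)c(OCc9ccccc9)c8)O4
A8 | alternative 3 | dimethyl 3-oxoglutarate | COC(=O)CC(=O)CC(=O)OC
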